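Remark on the chemistry: the lactol carbon of the target is a hemiacetal carbon that equilibrates through the ring-opened formyl acid, so the (S) enantiomer is taken to be obtainable and storable only as a crystalline solid, and the last step is planned for that.

## Structural features

The target is a depsidone. Ring A (A1 methoxy, A2 hydrogen, A3 methyl, A4 carbonyl-bearing, A5 ether oxygen, A6 formyl) and ring B (B1 ether oxygen, B2 ester oxygen, B3 hydrogen, B4 hydroxyl, B5 and B6 carrying the fused lactone) are tied by an aryl ester (A4–C(=O)–O–B2) and a diaryl ether (A5–O–B1) into a seven-membered 1,4-dioxepinone, and a five-membered hydroxy lactone is fused to B5–B6. The only stereocentre is the lactol carbon on B6, (S); it has no stereogenic neighbour and, as the hemiacetal of a formyl acid, it is configurationally labile through ring–chain tautomerism. Fragile groups are the aryl ester of the seven-membered ring (bases, nucleophiles), the lactol (any base opens it), the aldehyde on A6 between two oxygens and the free phenol on B4. The real difficulty is twofold: the diaryl ether joins two carbons (A5, B1) that are each flanked by two substituted positions, the worst case for an aryl–oxygen coupling, and the lactol configuration cannot be carried through a synthesis but must be fixed at the end. Ring A has the orsellinate pattern of a folded tetraketide: the carbonyl carbon on A4, the methyl group on the neighbouring A3, and oxygens on the alternate carbons A5 and A1. Because the A5 oxygen is the ether oxygen to B1, the polyketide chain can be assembled on the B1 oxygen as an aryl enol ether and ring A closed by forming the A3–A4 bond, so the hindered ether is never made by coupling; this is what the key step exploits.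

## Logic of the disconnections

23 ⇒ 21. No skeletal bond is cut; only the configuration of the lactol carbon is given up. This centre racemizes through the open formyl acid, so setting it earlier would be pointless; the gain is that every earlier intermediate is achiral or racemic. The forward step must let crystallization of one enantiomer, not a reaction in solution, decide the configuration.

21 ⇒ 20. The lactol C–O bond is cut and its two halves are masked, the B5 carboxyl as an acid-labile ester and the B6 formyl group as an acetal. The masked pair is inert to the bases used earlier and one acid treatment frees both. The demand is that the acid spares the aryl ester of the seven-membered ring and that the B5 ester is of a different kind from the ring A ester; two like esters could not be told apart.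

20 ⇒ 19. The seven-membered ring is opened at the C(=O)–O(B2) bond, its most labile bond, which is therefore made late. The gain is a seco acid whose rings are held only by the ether. The lactonization must pick the B2 hydroxyl; geometry secures this, since the B4 hydroxyl is para to the ether link and out of reach, so B2 and B4 may carry the same protecting group.

19 ⇒ 18. The acid and the two ring B phenols are capped with benzyl groups, and a bromine is placed on A2; all four leave under one neutral reduction. Benzyl and acetal are orthogonal, which two acid-labile groups on B2 and B6 would not be. The demand is that the reduction spares the aldehyde.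

18 ⇒ 17 ⇒ 16 ⇒ 15. The O–methyl bond, the A6–formyl bond and the A2–bromine bond are cut in turn. The formyl group is delivered by the A1 phenoxide to an ortho position; A2 (para to the ether oxygen, unscreened) is the expected site and not A6 (beneath the orthogonal ring B), so A2 is blocked first. The gain is 15, the product of the fold. The halogenation must prefer A2, and the block must leave without a step of its own, which it does in 18 → 19.

15 ⇒ 13. Key disconnection: the A3–A4 bond is cut and ring A unfolds into an eight-carbon chain on the B1 oxygen (C1 ester, C3 aryl enol ether, C5 and C7 ketones). The cut follows the orsellinate pattern; the gain is that ring A and the hindered ether both come from an acyclic chain. The forward step must make aldol closure beat acyl transfer to the ester and loss of aryloxide, which calls for a non-nucleophilic base.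

13 ⇒ 12 ⇒ 10, each with 11. The C6–C7 bond and then the C4–C5 bond are cut, each releasing one acetyl unit. A preformed acetoacetyl unit would need a ketone mask whose acidic removal endangers the acetal and the enol ether; two acetyl transfers need no mask. The gain is the simple crotonate 10. The demand is clean γ-deprotonation and then terminal deprotonation, without expulsion of aryloxide from the anions.

10 ⇒ 7 + 9, and 9 ⇒ 8. The enol ether C3–O bond is cut. The bond to the hindered B1 oxygen is thus made with a small linear electrophile in place of an aryl halide. The gain is two simple pieces. The demand is that B1 is the only free hydroxyl of 7 and that the B6 formyl group is masked, since a free ortho aldehyde would condense with the adduct.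

7 ⇒ 6 ⇒ 5. The acetal C–O bonds and then the B6–formyl bond are cut; the B1 phenol directs the carbon to its only free ortho position. The gain is 5, a benzoate whose three oxygens are already differentiated. The ester beside the incoming carbon must not capture the intermediate alkoxide, hence a bulky ester.

5 ⇒ 3 ⇒ 2 ⇒ 1. The B1–O bond is traced to a C–Br bond, the benzyl ethers to the phenols and the ester to the acid. A precursor with three like ether groups could not be differentiated later, whereas in 1 the future B1 oxygen is marked by bromine from the start. The gain is a commercial acid. The demand is a bromine-to-oxygen exchange that tolerates ester and ethers.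

## Other disconnections considered

Alternative 1: The cut is the A5–O bond, made as an enol ether while ring A is still a cyclohexane-1,3-dione. In the forward direction A2, in which a (6R)-6-methyl-2,4-dioxocyclohexane-1-carboxylic acid is esterified to the B2 oxygen, would be heated with acid under removal of water. The free B1 hydroxyl would condense with the ring ketone next to the ester carbon and give the tricyclic enol ether lactone A1, which must then be dehydrogenated, formylated and methylated.
- In its favour: the carbocycle of A2 comes from classical Michael–Claisen chemistry, and the ether and the seven-membered ring form in one step without any coupling.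
- Against it here: acid and heat are asked of a substrate with a dimethyl acetal and a β-keto aryl ester; a phenol is a weak partner for enol ether formation; the second ring carbonyl can condense between molecules; the stereocentre of A2 and A1 is spent on aromatization; and an oxidant must then act beside an electron-rich free phenol.
- Structure: equal to the chosen plan, since both avoid coupling two hindered arenes and both leave the formyl group for later.
- Mechanism: the alternative is better in that the seven-membered ring closes in the key step itself; the chosen fold is better in that it runs under mild base, where the acetal is safe, and aromatizes by loss of water without an oxidant.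
- Step economy: about equal, because the dehydrogenation offsets the saved lactonization.

Alternative 2: Three C–C bonds of ring A are cut at once. In the forward direction A4 carries a 2-diazo-4-methyl-3-oxopent-4-enoyl group on the B2 oxygen and a 3,3-diethoxyprop-1-ynyl group on the B1 oxygen. On irradiation, Wolff rearrangement would give a vinylketene, which would add [2+2] to the tethered ynol ether; four-electron ring opening, six-electron closure and tautomerization would then give the depsidone A3.
- In its favour: it is the most convergent of the four plans, and every substituent of ring A is fixed by connectivity, including the masked formyl group between the two oxygens; the seven-membered ring closes in the same step and no base is needed.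
- Against it here: an aryl ynol ether must be made on a fully substituted ring that carries esters; a carbene precursor is photolysed beside an electron-rich arene and several acetals; and the [2+2] step through a seven-membered tether has little close analogy.
- Structure: the alternative is better on the regiochemistry of the formyl carbon, which the chosen plan can only secure by a blocking group.
- Mechanism: a cascade of four pericyclic events leaves little room for adjustment, against one aldol closure in the chosen plan.
- Step economy: the key step does more, but installing the two tethered functions is expected to cost at least as many steps as the chosen chain assembly.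

Alternative 3: The cut is the A4–C(=O) bond of the lactone. In the forward direction A6, a preformed diaryl ether with a chloroformate on the B2 oxygen and a pinacol boronate on A4, would be treated with Pd(PPh3)4 (zerovalent palladium) and base. Insertion into the C–Cl bond, transmetalation and reductive elimination would give the depsidone A5.
- In its favour: ring A can be built beforehand with methoxy and formyl groups in place, and the lactone carbonyl comes from a C1 reagent, so no hindered benzoate has to be freed; the final acid unmasking is the same as in the chosen plan.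
- Against it here: the ether of A6 must first be made by coupling a phenol and an aryl halide that are both flanked on two sides, which is the hard bond of the target; aryloxycarbonyl palladium species tend to lose CO2; and a boronate between methyl and aryloxy groups transmetalates slowly and protodeboronates.
- Structure: the alternative is better on ring A regiochemistry and worse on the ether.
- Mechanism: both plans close a ring with one bond, but a seven-membered acyl Suzuki closure has little analogy, whereas the polyketide fold has close ones.
- Step economy: equal at best.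

Key step: step 10

In the names below, ArO stands for the ring B group 4,6-bis(benzyloxy)-3-(tert-butoxycarbonyl)-2-(dimethoxymethyl)phenoxy.

## Steps

Step 1
Reactants: 1 5-bromo-2,4-dihydroxybenzoic acid
Product: 2 tert-butyl 5-bromo-2,4-dihydroxybenzoate
Conditions: Me2NCH(OtBu)2 (4 equiv), toluene, 80 °C
Reagents that add atoms: N,N-dimethylformamide di-tert-butyl acetal, CN(C)C(OC(C)(C)C)OC(C)(C)C
Why: Esterification of a carboxylic acid by an amide acetal (tert-butyl transfer to the carboxylate from the protonated acetal), a reaction that phenols undergo far more slowly; the tert-butyl ester is chosen because it resists attack by a neighbouring alkoxide in step 4 and falls to acid together with the acetal in step 16.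

Step 2
Reactants: 2 tert-butyl 5-bromo-2,4-dihydroxybenzoate
Product: 3 tert-butyl 2,4-bis(benzyloxy)-5-bromobenzoate
Conditions: BnBr, K2CO3, DMF, 60 °C
Reagents that add atoms: benzyl bromide, BrCc1ccccc1
Why: Williamson etherification; warm DMF also benzylates the hydrogen-bonded phenol next to the ester, and the tert-butyl ester is inert to carbonate.

Step 3
Reactants: 3 tert-butyl 2,4-bis(benzyloxy)-5-bromobenzoate
Product: 5 tert-butyl 2,4-bis(benzyloxy)-5-hydroxybenzoate, via pinacol boronate 4 (not isolated)
Conditions: B2pin2, Pd(dppf)Cl2 (3 mol %), KOAc, 1,4-dioxane, 90 °C; then 30% aq. H2O2, NaOH, THF, 0 °C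
Reagents that add atoms: hydrogen peroxide, OO (the phenol oxygen); bis(pinacolato)diboron, CC1(C)OB(OC1(C)C)B1OC(C)(C)C(C)(C)O1 (boron and pinacol of intermediate 4 only)
Why: Miyaura borylation followed by oxidation of the C–B bond at the same carbon; this turns the brominated position into the one free phenol of ring B (B1) while B2 and B4 are already capped.

Step 4
Reactants: 5 tert-butyl 2,4-bis(benzyloxy)-5-hydroxybenzoate
Product: 6 tert-butyl 4,6-bis(benzyloxy)-2-formyl-3-hydroxybenzoate
Conditions: MgCl2, Et3N, (CH2O)n, MeCN, 80 °C
Reagents that add atoms: formaldehyde (as paraformaldehyde), C=O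
Why: Casnati–Skattebøl ortho-formylation: the magnesium phenoxide delivers formaldehyde to its only free ortho position (B6) and a second formaldehyde accepts hydride; the bulky tert-butyl ester beside the new carbon should resist the transient magnesium alkoxide, which a methyl ester could trap as a phthalide.

Step 5
Reactants: 6 tert-butyl 4,6-bis(benzyloxy)-2-formyl-3-hydroxybenzoate
Product: 7 tert-butyl 4,6-bis(benzyloxy)-2-(dimethoxymethyl)-3-hydroxybenzoate
Conditions: HC(OMe)3, MeOH, pyridinium p-toluenesulfonate (cat.), 25 °C; Et3N quench
Reagents that add atoms: trimethyl orthoformate, COC(OC)OC; methanol, CO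
Why: Acid-catalysed acetalization with the orthoformate as water scavenger; the mask prevents condensation of the ortho aldehyde with the chain in steps 7 to 10, and the weak acid catalyst should leave the tert-butyl ester intact.

Step 6
Reactants: 8 but-2-ynoic acid
Product: 9 benzyl but-2-ynoate
Conditions: BnBr, K2CO3, DMF, 25 °C
Reagents that add atoms: benzyl bromide, BrCc1ccccc1
Why: Carboxylate O-alkylation (SN2); the benzyl ester of the future ring A can be removed by hydrogenolysis without touching the tert-butyl ester of ring B.

Step 7
Reactants: 7 tert-butyl 4,6-bis(benzyloxy)-2-(dimethoxymethyl)-3-hydroxybenzoate; 9 benzyl but-2-ynoate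
Product: 10 benzyl (2E)-3-(ArO)but-2-enoate
Conditions: Cs2CO3 (0.3 equiv), DMF, 60 °C
Reagents that add atoms: none
Why: Base-catalysed oxa-Michael addition of the phenoxide to the β-carbon of the ynoate (directly or through the allenoate formed under the same base); reversible addition should settle the enol ether as the E isomer, aryloxy trans to the ester.

Step 8
Reactants: 10 benzyl (2E)-3-(ArO)but-2-enoate; 11 N-methoxy-N-methylacetamide
Product: 12 benzyl (2E)-3-(ArO)-5-oxohex-2-enoate
Conditions: LiN(iPr)2 (1.1 equiv), THF, −78 °C; then 11, −78 → −40 °C; AcOH, −78 °C
Reagents that add atoms: none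
Why: γ-Deprotonation gives the extended dienolate, which attacks the amide through its γ-carbon (Weinreb ketone synthesis); the chelated tetrahedral adduct holds the ketone back until the quench, so the more acidic product cannot protonate the dienolate, and loss of aryloxide from the dienolate is the reverse of a favourable addition to an allenoate.

Step 9
Reactants: 12 benzyl (2E)-3-(ArO)-5-oxohex-2-enoate; 11 N-methoxy-N-methylacetamide
Product: 13 benzyl (2E)-3-(ArO)-5,7-dioxooct-2-enoate
Conditions: LiN(iPr)2 (2.3 equiv), THF, −78 → −40 °C; then 11, −78 → −30 °C; AcOH, −78 °C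
Reagents that add atoms: none
Why: Terminal acylation of a 1,3-dicarbonyl-type dianion: the first equivalent of base removes a proton from C4, the second from the methyl carbon C6, and the last-formed, most reactive carbanion attacks the Weinreb amide; in the dianion the ester is part of the enolate and cannot be attacked by C6.

Step 10
Reactants: 13 benzyl (2E)-3-(ArO)-5,7-dioxooct-2-enoate
Product: 15 benzyl 2-(ArO)-4-hydroxy-6-methylbenzoate, via aldol adduct 14 (not isolated)
Conditions: Cs2CO3 (2 equiv), THF, 0 → 40 °C; pH 5 phosphate buffer work-up
Reagents that add atoms: none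
Why: Cs2CO3 first forms the diketonate at C6, but the reacting species is the minor tautomeric anion deprotonated at C4, a glutaconate-type dienolate delocalized over the C5 ketone and, through the aryl enol ether, over the ester. Its ester α-carbon C2 adds to the C7 methyl ketone in a 6-(enolendo)-exo-trig aldol closure to give carbinol 14, which loses water by E1cB elimination and tautomerizes to the phenoxide of 15, so that aromatization makes the sequence irreversible. The closest known reaction type is the biomimetic aldol cyclization of 3,5,7-trioxo esters to orsellinates, including variants in which the 3-carbonyl is held as an alkyl enol ether (alkoxide-opened 4-alkoxy-6-acetonylpyranones, diketo dioxinones); an aryl enol ether in that role extends the same substrate class. Ring A is the only ring closed, and the two stereocentres of 14 form without control and are erased on aromatization, so the step sets no stereocentre. The selectivity needed is C2-to-C7 aldol addition over attack of the diketonate carbon or oxygen on the ester (Claisen closure to an acylphloroglucinol ether, lactonization to a pyranone) and over loss of ring B by addition–elimination at C3. The substrate should secure it because the ester is a vinylogous carbonate, deactivated by the aryloxy group and by the charge of the dienolate, while the methyl ketone is the most electrophilic carbon; a carbonate base with a large, weakly chelating cation offers neither a nucleophile nor a template for Claisen closure, and any pyranone formed can be reopened by the benzyl alkoxide it releases, whereas the arene cannot revert. The fold puts the ring B oxygen on A5, the methyl group ortho to the ester and a free phenol para to it in one operation.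

Step 11
Reactants: 15 benzyl 2-(ArO)-4-hydroxy-6-methylbenzoate
Product: 16 benzyl 3-bromo-6-(ArO)-4-hydroxy-2-methylbenzoate
Conditions: NBS (1.0 equiv), MeCN, −20 → 0 °C
Reagents that add atoms: N-bromosuccinimide, O=C1CCC(=O)N1Br
Why: Electrophilic aromatic bromination of the phenol: of its two ortho positions A2 is para to the aryloxy group and open, whereas A6 lies beneath the orthogonal ring B, so bromine should block the position that a formylation would otherwise choose.

Step 12
Reactants: 16 benzyl 3-bromo-6-(ArO)-4-hydroxy-2-methylbenzoate
Product: 17 benzyl 3-bromo-6-(ArO)-5-formyl-4-hydroxy-2-methylbenzoate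
Conditions: MgCl2, Et3N, (CH2O)n, MeCN, 80 °C
Reagents that add atoms: formaldehyde (as paraformaldehyde), C=O
Why: Casnati–Skattebøl ortho-formylation; with A2 blocked the magnesium phenoxide can deliver formaldehyde only to A6, between the two ring A oxygens, and 2-bromophenols are standard substrates of this reaction.

Step 13
Reactants: 17 benzyl 3-bromo-6-(ArO)-5-formyl-4-hydroxy-2-methylbenzoate
Product: 18 benzyl 3-bromo-6-(ArO)-5-formyl-4-methoxy-2-methylbenzoate
Conditions: MeI, K2CO3, DMF, 25 °C
Reagents that add atoms: iodomethane, CI
Why: Williamson O-methylation of the hydrogen-bonded phenol; carbonate in DMF leaves the esters, the acetal and the aldehyde untouched.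

Step 14
Reactants: 18 benzyl 3-bromo-6-(ArO)-5-formyl-4-methoxy-2-methylbenzoate
Product: 19 2-[3-(tert-butoxycarbonyl)-2-(dimethoxymethyl)-4,6-dihydroxyphenoxy]-3-formyl-4-methoxy-6-methylbenzoic acid
Conditions: H2 (1 atm), 10% Pd/C, NaOAc, EtOAc–THF, 25 °C
Reagents that add atoms: none
Why: Catalytic hydrogenolysis cleaves the benzyl ester and both benzyl ethers and replaces the blocking bromine by hydrogen in one operation; acetate (not an amine, which would stop benzyl ether cleavage) takes up HBr so that acetal and tert-butyl ester survive, and the aldehyde, flanked on both sides, should be reduced much more slowly in an aprotic solvent.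

Step 15
Reactants: 19 2-[3-(tert-butoxycarbonyl)-2-(dimethoxymethyl)-4,6-dihydroxyphenoxy]-3-formyl-4-methoxy-6-methylbenzoic acid
Product: 20 tert-butyl 6-(dimethoxymethyl)-4-formyl-8-hydroxy-3-methoxy-1-methyl-11-oxo-11H-dibenzo[b,e][1,4]dioxepine-7-carboxylate
Conditions: DCC, DMAP (cat.), CH2Cl2 (0.005 M), 0 → 25 °C
Reagents that add atoms: none
Why: Carbodiimide lactonization of Steglich type: only the B2 hydroxyl can reach the activated carboxyl, through a seven-membered transition state, while the B4 hydroxyl is para to the ether link and hydrogen-bonded to its ester; high dilution suppresses intermolecular esters.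

Step 16
Reactants: 20 tert-butyl 6-(dimethoxymethyl)-4-formyl-8-hydroxy-3-methoxy-1-methyl-11-oxo-11H-dibenzo[b,e][1,4]dioxepine-7-carboxylate
Product: 21 racemic 1,4-dihydroxy-10-methoxy-8-methyl-3,7-dioxo-1,3-dihydro-7H-isobenzofuro[4,5-b][1,4]benzodioxepine-11-carbaldehyde
Conditions: CF3CO2H–H2O 9:1, 25 °C
Reagents that add atoms: water, O
Why: Acidolysis of the tert-butyl ester (loss of 2-methylpropene) and hydrolysis of the acetal free an ortho-formyl benzoic acid, which closes spontaneously to the five-membered lactol (ring–chain tautomerism); the aryl ester of the seven-membered ring is stable to aqueous acid, and the lactol forms as the racemate.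

Step 17
Reactants: 21 racemic 1,4-dihydroxy-10-methoxy-8-methyl-3,7-dioxo-1,3-dihydro-7H-isobenzofuro[4,5-b][1,4]benzodioxepine-11-carbaldehyde
Product: 23 (1S)-1,4-dihydroxy-10-methoxy-8-methyl-3,7-dioxo-1,3-dihydro-7H-isobenzofuro[4,5-b][1,4]benzodioxepine-11-carbaldehyde, via mandelic acid cocrystal 22 (not isolated)
Conditions: mandelic acid (1 equiv, whichever enantiomer delivers the (S)-lactol), Et3N (5 mol %), EtOAc–heptane slurry, 40 → 5 °C; filter cake washed with ice-cold water
Reagents that add atoms: mandelic acid, OC(C(=O)O)c1ccccc1 (held in intermediate 22 only, none in 23)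
Why: Proposed new method: the lactol racemizes in solution through the ring-opened, achiral formyl acid (ring–chain tautomerism, speeded by a trace of base), so if one enantiomer leaves as a less soluble hydrogen-bonded 1:1 cocrystal with a single-enantiomer acid the whole sample should drain into it, and the water-soluble co-former is then washed out of the solid with cold water without redissolving the lactol; the (S) configuration is set by the co-former, whose enantiomer (and, if need be, identity) is chosen by a screen so that the (S)-lactol is the one that crystallizes; the closest known reaction types are cocrystallization-induced deracemization of base-labile ketones and crystallization-induced epimerization of alkoxy butenolide acetals.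

## Compound list

1 | 5-bromo-2,4-dihydroxybenzoic acid | OC(=O)c1cc(Br)c(O)cc1O | starting material
2 | tert-butyl 5-bromo-2,4-dihydroxybenzoate | CC(C)(C)OC(=O)c1cc(Br)c(O)cc1O | intermediate
3 | tert-butyl 2,4-bis(benzyloxy)-5-bromobenzoate | CC(C)(C)OC(=O)c1cc(Br)c(OCc2ccccc2)cc1OCc1ccccc1 | intermediate
4 | tert-butyl 2,4-bis(benzyloxy)-5-(4,4,5,5-tetramethyl-1,3,2-dioxaborolan-2-yl)benzoate | CC(C)(C)OC(=O)c1cc(B2OC(C)(C)C(C)(C)O2)c(OCc2ccccc2)cc1OCc1ccccc1 | intermediate
5 | tert-butyl 2,4-bis(benzyloxy)-5-hydroxybenzoate | CC(C)(C)OC(=O)c1cc(O)c(OCc2ccccc2)cc1OCc1ccccc1 | intermediate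
6 | tert-butyl 4,6-bis(benzyloxy)-2-formyl-3-hydroxybenzoate | CC(C)(C)OC(=O)c1c(C=O)c(O)c(OCc2ccccc2)cc1OCc1ccccc1 | intermediate
7 | tert-butyl 4,6-bis(benzyloxy)-2-(dimethoxymethyl)-3-hydroxybenzoate | CC(C)(C)OC(=O)c1c(C(OC)OC)c(O)c(OCc2ccccc2)cc1OCc1ccccc1 | intermediate
8 | but-2-ynoic acid | CC#CC(=O)O | starting material
9 | benzyl but-2-ynoate | CC#CC(=O)OCc1ccccc1 | intermediate
10 | benzyl (2E)-3-[4,6-bis(benzyloxy)-3-(tert-butoxycarbonyl)-2-(dimethoxymethyl)phenoxy]but-2-enoate | C/C(Oc1c(OCc2ccccc2)cc(OCc2ccccc2)c(C(=O)OC(C)(C)C)c1C(OC)OC)=C\C(=O)OCc1ccccc1 | intermediate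
11 | N-methoxy-N-methylacetamide | CC(=O)N(C)OC | starting material
12 | benzyl (2E)-3-[4,6-bis(benzyloxy)-3-(tert-butoxycarbonyl)-2-(dimethoxymethyl)phenoxy]-5-oxohex-2-enoate | CC(=O)C/C(Oc1c(OCc2ccccc2)cc(OCc2ccccc2)c(C(=O)OC(C)(C)C)c1C(OC)OC)=C\C(=O)OCc1ccccc1 | intermediate
13 | benzyl (2E)-3-[4,6-bis(benzyloxy)-3-(tert-butoxycarbonyl)-2-(dimethoxymethyl)phenoxy]-5,7-dioxooct-2-enoate | CC(=O)CC(=O)C/C(Oc1c(OCc2ccccc2)cc(OCc2ccccc2)c(C(=O)OC(C)(C)C)c1C(OC)OC)=C\C(=O)OCc1ccccc1 | intermediate
14 | benzyl 2-[4,6-bis(benzyloxy)-3-(tert-butoxycarbonyl)-2-(dimethoxymethyl)phenoxy]-6-hydroxy-6-methyl-4-oxocyclohex-2-ene-1-carboxylate (mixture of racemic diastereomers) | CC1(O)CC(=O)C=C(Oc2c(OCc3ccccc3)cc(OCc3ccccc3)c(C(=O)OC(C)(C)C)c2C(OC)OC)C1C(=O)OCc1ccccc1 | intermediate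
15 | benzyl 2-[4,6-bis(benzyloxy)-3-(tert-butoxycarbonyl)-2-(dimethoxymethyl)phenoxy]-4-hydroxy-6-methylbenzoate | Cc1cc(O)cc(Oc2c(OCc3ccccc3)cc(OCc3ccccc3)c(C(=O)OC(C)(C)C)c2C(OC)OC)c1C(=O)OCc1ccccc1 | intermediate
16 | benzyl 3-bromo-6-[4,6-bis(benzyloxy)-3-(tert-butoxycarbonyl)-2-(dimethoxymethyl)phenoxy]-4-hydroxy-2-methylbenzoate | Cc1c(Br)c(O)cc(Oc2c(OCc3ccccc3)cc(OCc3ccccc3)c(C(=O)OC(C)(C)C)c2C(OC)OC)c1C(=O)OCc1ccccc1 | intermediate
17 | benzyl 3-bromo-6-[4,6-bis(benzyloxy)-3-(tert-butoxycarbonyl)-2-(dimethoxymethyl)phenoxy]-5-formyl-4-hydroxy-2-methylbenzoate | Cc1c(Br)c(O)c(C=O)c(Oc2c(OCc3ccccc3)cc(OCc3ccccc3)c(C(=O)OC(C)(C)C)c2C(OC)OC)c1C(=O)OCc1ccccc1 | intermediate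
18 | benzyl 3-bromo-6-[4,6-bis(benzyloxy)-3-(tert-butoxycarbonyl)-2-(dimethoxymethyl)phenoxy]-5-formyl-4-methoxy-2-methylbenzoate | Cc1c(Br)c(OC)c(C=O)c(Oc2c(OCc3ccccc3)cc(OCc3ccccc3)c(C(=O)OC(C)(C)C)c2C(OC)OC)c1C(=O)OCc1ccccc1 | intermediate
19 | 2-[3-(tert-butoxycarbonyl)-2-(dimethoxymethyl)-4,6-dihydroxyphenoxy]-3-formyl-4-methoxy-6-methylbenzoic acid | COc1cc(C)c(C(=O)O)c(Oc2c(O)cc(O)c(C(=O)OC(C)(C)C)c2C(OC)OC)c1C=O | intermediate
20 | tert-butyl 6-(dimethoxymethyl)-4-formyl-8-hydroxy-3-methoxy-1-methyl-11-oxo-11H-dibenzo[b,e][1,4]dioxepine-7-carboxylate | COc1cc(C)c2c(c1C=O)Oc1c(cc(O)c(C(=O)OC(C)(C)C)c1C(OC)OC)OC2=O | intermediate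
21 | racemic 1,4-dihydroxy-10-methoxy-8-methyl-3,7-dioxo-1,3-dihydro-7H-isobenzofuro[4,5-b][1,4]benzodioxepine-11-carbaldehyde (racemic lactol) | COc1cc(C)c2c(c1C=O)Oc1c(cc(O)c3c1C(O)OC3=O)OC2=O | intermediate
22 | 1:1 cocrystal of the (S)-lactol 23 with mandelic acid (co-former stereocentre left unspecified in the SMILES here and in step 17) | COc1cc(C)c2c(c1C=O)Oc1c(cc(O)c3c1[C@@H](O)OC3=O)OC2=O.OC(C(=O)O)c1ccccc1 | intermediate
23 | (1S)-1,4-dihydroxy-10-methoxy-8-methyl-3,7-dioxo-1,3-dihydro-7H-isobenzofuro[4,5-b][1,4]benzodioxepine-11-carbaldehyde, lactol carbon (S) | COc1cc(C)c2c(c1C=O)Oc1c(cc(O)c3c1[C@@H](O)OC3=O)OC2=O | target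

## Step count and least certain steps

Total step count: 17. Longest linear sequence: 16 steps (steps 1 to 5 and 7 to 17, from 1); step 6 is a one-step side branch.

Step 17 (crystallization-induced asymmetric transformation). Most likely failure: no discriminating cocrystal nucleates, or part of the lactol racemizes while it passes through solution during the release wash, because the stereocentre is labile whenever it is dissolved. Fallback with known chemistry: from 21, the enantiomers are separated by chromatography on a polysaccharide chiral stationary phase at low temperature with a neutral aprotic eluent. The (S) fraction is collected cold and crystallized at once to give 23, and the other fraction is re-equilibrated with a trace of base and recycled. This fallback makes no new compound (entry F0).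

Step 10 (key step). Most likely failure: acyl transfer to the ester from the diketonate (lactonization or Claisen closure), loss of the aryloxide by addition–elimination, or a stalled aldol addition because the C7 carbonyl stays locked in the diketonate. Fallback: from 10, the γ-dienolate is acylated with N-methoxy-N-methylbut-2-ynamide F1 (made from 8 by amide coupling) to give the ynone benzyl (2E)-3-(ArO)-5-oxooct-2-en-6-ynoate F2. Cs2CO3 then closes ring A by 6-endo-dig conjugate addition of C2 to the ynone and tautomerization, which returns to the route at 15. The same bond is formed, but no 1,3-diketone is present, so the C4 carbanion is the only one that can form and no dehydration is needed.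

Step 9 (dianion acylation). Most likely failure: fragmentation of the dianion by expulsion of the aryloxide, or incomplete second deprotonation followed by self-condensation, because two charges sit in one conjugated system next to a leaving group. Fallback without a polyanion: from 10, the γ-dienolate is acylated with racemic N-methoxy-N-methyl-3-[(triethylsilyl)oxy]butanamide F3 (from ethyl 3-hydroxybutanoate) to give benzyl (2E)-3-(ArO)-5-oxo-7-[(triethylsilyl)oxy]oct-2-enoate F4. Buffered HF·pyridine frees benzyl (2E)-3-(ArO)-7-hydroxy-5-oxooct-2-enoate F5, and Dess–Martin periodinane oxidizes it to 13.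

Step 11 (blocking bromination). Most likely failure: loss of site selectivity, with bromine entering A6, or double bromination, because both ortho positions of the phenol are activated. Fallback that uses the other regiochemistry: from 15, if bromination favours A6, the isomer benzyl 3-bromo-2-(ArO)-4-hydroxy-6-methylbenzoate F6 is O-methylated to benzyl 3-bromo-2-(ArO)-4-methoxy-6-methylbenzoate F7. Bromine–magnesium exchange (iPrMgCl·LiCl, THF, −20 °C) and DMF turn the bromide itself into the aldehyde benzyl 2-(ArO)-3-formyl-4-methoxy-6-methylbenzoate F8, and hydrogenolysis of F8 as in step 14 returns to the route at 19.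

Step 14 (hydrogenolysis). Most likely failure: over-reduction of the ring A aldehyde before the hindered benzyl ethers are gone. Fallback by protection: from 18, the aldehyde is converted with HC(OMe)3, MeOH and pyridinium p-toluenesulfonate into the acetal benzyl 3-bromo-6-(ArO)-5-(dimethoxymethyl)-4-methoxy-2-methylbenzoate F9. Hydrogenolysis gives the acid 2-[3-(tert-butoxycarbonyl)-2-(dimethoxymethyl)-4,6-dihydroxyphenoxy]-3-(dimethoxymethyl)-4-methoxy-6-methylbenzoic acid F10. Lactonization as in step 15 gives tert-butyl 4,6-bis(dimethoxymethyl)-8-hydroxy-3-methoxy-1-methyl-11-oxo-11H-dibenzo[b,e][1,4]dioxepine-7-carboxylate F11, and the acid treatment of step 16 removes both acetals and the tert-butyl ester, returning to the route at 21.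

## Further compounds

F0 | step 17 | none | none
F1 | step 10 | N-methoxy-N-methylbut-2-ynamide | CC#CC(=O)N(C)OC
F2 | step 10 | benzyl (2E)-3-(ArO)-5-oxooct-2-en-6-ynoate | CC#CC(=O)C/C(Oc1c(OCc2ccccc2)cc(OCc2ccccc2)c(C(=O)OC(C)(C)C)c1C(OC)OC)=C\C(=O)OCc1ccccc1
F3 | step 9 | racemic N-methoxy-N-methyl-3-[(triethylsilyl)oxy]butanamide | CC[Si](CC)(CC)OC(C)CC(=O)N(C)OC
F4 | step 9 | benzyl (2E)-3-(ArO)-5-oxo-7-[(triethylsilyl)oxy]oct-2-enoate (racemic at C7) | CC[Si](CC)(CC)OC(C)CC(=O)C/C(Oc1c(OCc2ccccc2)cc(OCc2ccccc2)c(C(=O)OC(C)(C)C)c1C(OC)OC)=C\C(=O)OCc1ccccc1
F5 | step 9 | benzyl (2E)-3-(ArO)-7-hydroxy-5-oxooct-2-enoate (racemic at C7) | CC(O)CC(=O)C/C(Oc1c(OCc2ccccc2)cc(OCc2ccccc2)c(C(=O)OC(C)(C)C)c1C(OC)OC)=C\C(=O)OCc1ccccc1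
F6 | step 11 | benzyl 3-bromo-2-(ArO)-4-hydroxy-6-methylbenzoate | Cc1cc(O)c(Br)c(Oc2c(OCc3ccccc3)cc(OCc3ccccc3)c(C(=O)OC(C)(C)C)c2C(OC)OC)c1C(=O)OCc1ccccc1
F7 | step 11 | benzyl 3-bromo-2-(ArO)-4-methoxy-6-methylbenzoate | Cc1cc(OC)c(Br)c(Oc2c(OCc3ccccc3)cc(OCc3ccccc3)c(C(=O)OC(C)(C)C)c2C(OC)OC)c1C(=O)OCc1ccccc1
F8 | step 11 | benzyl 2-(ArO)-3-formyl-4-methoxy-6-methylbenzoate | Cc1cc(OC)c(C=O)c(Oc2c(OCc3ccccc3)cc(OCc3ccccc3)c(C(=O)OC(C)(C)C)c2C(OC)OC)c1C(=O)OCc1ccccc1
F9 | step 14 | benzyl 3-bromo-6-(ArO)-5-(dimethoxymethyl)-4-methoxy-2-methylbenzoate | Cc1c(Br)c(OC)c(C(OC)OC)c(Oc2c(OCc3ccccc3)cc(OCc3ccccc3)c(C(=O)OC(C)(C)C)c2C(OC)OC)c1C(=O)OCc1ccccc1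
F10 | step 14 | 2-[3-(tert-butoxycarbonyl)-2-(dimethoxymethyl)-4,6-dihydroxyphenoxy]-3-(dimethoxymethyl)-4-methoxy-6-methylbenzoic acid | COc1cc(C)c(C(=O)O)c(Oc2c(O)cc(O)c(C(=O)OC(C)(C)C)c2C(OC)OC)c1C(OC)OC
F11 | step 14 | tert-butyl 4,6-bis(dimethoxymethyl)-8-hydroxy-3-methoxy-1-methyl-11-oxo-11H-dibenzo[b,e][1,4]dioxepine-7-carboxylate | COc1cc(C)c2c(c1C(OC)OC)Oc1c(cc(O)c(C(=O)OC(C)(C)C)c1C(OC)OC)OC2=O
A1 | alternative 1 | tricyclic aryl enol ether lactone with ring A as a (R)-methylcyclohexenone, product of the key step | C[C@@H]1CC(=O)CC2=C1C(=O)Oc1cc(O)c(C(=O)OC)c(C(OC)OC)c1O2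
A2 | alternative 1 | 2,5-dihydroxy-3-(dimethoxymethyl)-4-(methoxycarbonyl)phenyl (6R)-6-methyl-2,4-dioxocyclohexane-1-carboxylate, precursor of the key step | C[C@@H]1CC(=O)CC(=O)C1C(=O)Oc1cc(O)c(C(=O)OC)c(C(OC)OC)c1O
A3 | alternative 2 | depsidone with free ring A phenol, formyl group as diethyl acetal, ring B with methoxymethyl ether, methyl ester and dimethyl acetal, product of the key step | Oc1cc(C)c2c(c1C(OCC)OCC)Oc1c(cc(OCOC)c(C(=O)OC)c1C(OC)OC)OC2=O
A4 | alternative 2 | methyl 3-(3,3-diethoxyprop-1-ynyloxy)-4-(2-diazo-4-methyl-3-oxopent-4-enoyloxy)-2-(dimethoxymethyl)-6-(methoxymethoxy)benzoate, precursor of the key step | CCOC(OCC)C#COc1c(OC(=O)C(=[N+]=[N-])C(=O)C(C)=C)cc(OCOC)c(C(=O)OC)c1C(OC)OC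
A5 | alternative 3 | depsidone with ring A complete, ring B with methoxymethyl ether, methyl ester and dimethyl acetal, product of the key step | COc1cc(C)c2c(c1C=O)Oc1c(cc(OCOC)c(C(=O)OC)c1C(OC)OC)OC2=O
A6 | alternative 3 | diaryl ether with a chloroformate on the B2 oxygen and a pinacol boronate on A4, precursor of the key step | COc1cc(C)c(B2OC(C)(C)C(C)(C)O2)c(Oc2c(OC(=O)Cl)cc(OCOC)c(C(=O)OC)c2C(OC)OC)c1C=O
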